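## Retrosynthetic overview

1. Guidongnin (15) comes from a one-pot reduction of the 11,15-diketone 14, which sets C11 and C15.
2. The D ring (C13–C16) comes from an intramolecular Rauhut–Currier closure of vinyl ketone/enone 13. The C8–C15 bond comes from an aldol of the δ-lactone enolate with acrolein.
3. The C9–C10 bond, the C20–O bond and the δ-lactone form in one visible-light formal [4+2] between exocyclic alkene 7 and the achiral acid 9. Ring C is bought as an arene.
4. The A ring and γ-lactone 7 come from (S)-carvone. Double α′-alkylation sets C4, followed by carbonylative lactonisation, excision of the isopropenyl group and deconjugation.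
5. Ring order: A (bought) → γ-lactone → δ-lactone with ring C attached → D.

Assumption: ent-kaurane numbering is used, with α/β as in the usual drawing (C20 α). C8 of 10 and C15 of 12 are carried as mixtures because both centres are reset later.

## Route

**Step 1**
Reactants: 1, (S)-(+)-carvone
Product: 2, 6-methylcarvone (5S; C6 epimers)
Conditions: LDA, THF, −78 °C; MeI, −78→0 °C
Reagents that add atoms: iodomethane, CI
Why: Kinetic α′-enolate alkylation of the cross-conjugated enone, where the new C6 centre is irrelevant because it is re-enolised in Step 2.

**Step 2**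
Reactants: 2
Product: 3, (5R,6S)-6-(hydroxymethyl)-2,6-dimethyl-5-isopropenylcyclohex-2-enone (CH2OH trans to isopropenyl)
Conditions: LDA, THF, −78 °C; CH2O (g)
Reagents that add atoms: formaldehyde, C=O
Why: Aldol hydroxymethylation of the tetrasubstituted α′-enolate, in which the pseudo-axial isopropenyl group on the adjacent bought stereocentre blocks one face so CH2O enters anti to it and fixes the future C4 (Me β, CH2OH α).

**Step 3**
Reactants: 3
Product: 4, (5R,6S)-6-(hydroxymethyl)-2,6-dimethyl-5-isopropenylcyclohex-1-enyl triflate
Conditions: L-Selectride (2.2 equiv), THF, −78 °C; PhNTf2, −78→23 °C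
Reagents that add atoms: N-phenyl-bis(triflimide), O=S(=O)(N(c1ccccc1)S(=O)(=O)C(F)(F)F)C(F)(F)F
Why: Conjugate hydride reduction gives the regiodefined tetrasubstituted enolate, which is trapped as its enol triflate while the first hydride equivalent parks the neopentyl OH as an unreactive borate, and no stereocentre is made.

**Step 4**
Reactants: 4
Product: 5, (3aR,4R)-3a,7-dimethyl-4-isopropenyl-3a,4,5,6-tetrahydro-2-benzofuran-1(3H)-one
Conditions: Pd(PPh3)4 (5 mol %), CO (1 atm), n-Bu3N, LiCl, MeCN, 65 °C
Reagents that add atoms: carbon monoxide, [C-]#[O+]
Why: Pd(0)-catalysed carbonylative lactonisation of a hydroxy vinyl triflate (oxidative addition, CO insertion, intramolecular alkoxide capture) installs C6 and closes the five-membered lactone.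

**Step 5**
Reactants: 5
Product: 6, (3aR)-3a,7-dimethyl-3a,4,5,6-tetrahydro-2-benzofuran-1(3H)-one
Conditions: O3, MeOH, −78 °C; then PhSH, FeSO4·7H2O, −78→23 °C
Reagents that add atoms: none
Why: Hydrodealkenylation (Criegee ozonolysis to the α-methoxy hydroperoxide, Fe(II)-induced alkoxy-radical β-scission, H-transfer from PhSH), in which ozone takes only the electron-rich 1,1-disubstituted alkene, the tetrasubstituted enoate survives, and the relay stereocentre becomes CH2 after having set C4.

**Step 6**
Reactants: 6
Product: 7, (3aR,7aS)-3a-methyl-7-methylidenehexahydro-2-benzofuran-1(3H)-one (cis-fused; C10=C20H2)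
Conditions: LDA, THF–DMPU, −78 °C; AcOH, −78 °C
Reagents that add atoms: none
Why: Deconjugative protonation, in which LDA removes a γ-H from the methyl group held syn to the locked lactone carbonyl and kinetic α-protonation of the exocyclic dienolate gives the β,γ-isomer with C5–H placed to give the only unstrained (cis) ring fusion, so C5 is controlled by C4.

**Step 7**
Reactants: 8, 3-methoxybenzoic acid
Product: 9, 3-oxocyclohex-1-ene-1-carboxylic acid
Conditions: Li, NH3(l)/THF, −78 °C; NH4Cl; then 2 M HCl, 60 °C
Reagents that add atoms: water, O
Why: Birch reduction to the 1,4-dihydro acid, then enol-ether hydrolysis and acid-catalysed alkene migration into conjugation with both carbonyls, giving an achiral product.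

**Step 8 (key step)**
Reactants: 7; 9 (1.5 equiv)
Product: 10, keto bis-lactone: spiro δ-lactone (C7–O–C20) fused to a cyclohexanone ring C (C11=O); C10 with C9 β and C20 α; H9 β; C8–H epimers
Conditions: 9-mesityl-3,6-di-t-Bu-10-phenylacridinium BF4 (5 mol %), (PhS)2 (10 mol %), 2,6-lutidine (0.2 equiv), DCE, 450 nm LEDs, 23 °C
Reagents that add atoms: none
Why: Proposed new method: a visible-light formal [4+2] polar-radical-crossover δ-lactonisation in which the excited acridinium (E* ≈ +2.1 V) oxidises the carboxylate of 9 to an sp2-bound, slowly decarboxylating acyloxy radical that adds to the CH2 terminus of 7 (anti-Markovnikov C20–O bond), the nucleophilic tertiary C10 radical closes 6-endo on C9 (the unsubstituted carbon of the doubly activated, fumarate-like alkene) rather than 5-exo on fully substituted C8, and the C8 α-acyl radical is quenched by PhSH/acridinyl turnover; C9 bonds to the convex β face of the bicyclic radical, anti to C6 and the axial C19 arm (sets C10), through a chair-like ring with C5 and C11 both equatorial (sets C9, which is also epimerisable α to the ketone toward this same isomer); the closest known reaction types are the acridinium polar-radical-crossover cycloaddition of alkenes with unsaturated acids (5-exo, γ-butyrolactones) and Giese additions of tertiary radicals.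

**Step 9**
Reactants: 10; 11, acrolein (1.05 equiv)
Product: 12, C8-quaternary aldol: 8-(1-hydroxyprop-2-enyl) keto bis-lactone, C15 cis to H9 (β), C15 epimers
Conditions: LDA (2.2 equiv), THF, −78 °C; 11; AcOH quench at −78 °C
Reagents that add atoms: none beyond reactant 11 (acrolein, C=CC=O)
Why: Aldol addition via a keto-lactone dianion, in which the first LDA equivalent parks the ketone as its kinetic C12 enolate, the second forms the more basic δ-lactone enolate that alone adds 1,2 to one equivalent of acrolein, and the aldehyde reaches C8 on the face of the perpendicular C9–H because the other face is flanked by C10 and C11 (sets C8).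

**Step 10**
Reactants: 12
Product: 13, 8-acryloyl-11-oxo-12-ene bis-lactone (vinyl ketone plus cyclohexenone)
Conditions: IBX (5 equiv), DMSO–PhF, 23 °C then 75 °C
Reagents that add atoms: none
Why: IBX oxidation converts the allylic alcohol to the vinyl ketone at room temperature (erasing the C15 mixture) and, on heating, dehydrogenates the ketone α,β, which can only occur toward C12=C13 because C8 and C10 are quaternary.

**Step 11**
Reactants: 13
Product: 14, 11,15-dioxo-6,7-seco-ent-kaur-16-ene-6,19:7,20-diolide
Conditions: PMe3 (0.3 equiv), t-AmOH, 23 °C
Reagents that add atoms: none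
Why: Intramolecular Rauhut–Currier reaction in which PMe3 adds to the unhindered vinyl ketone, the enolate carbon C16 adds 5-exo to C13 of the enone, and proton transfer with loss of phosphine restores C16=C17, while the two-atom tether from C8 can only reach the C13 face syn to C15, so C13 is dictated by C8.

**Step 12**
Reactants: 14
Product: 15, guidongnin (4R,5R,8S,9S,10R,11R,13S,15R)
Conditions: NaBH4, CeCl3·7H2O, MeOH, −78→0 °C
Reagents that add atoms: none
Why: Luche reduction of both ketones, in which hydride reaches the C15 enone 1,2 from the exo face (the side of the one-carbon C14 bridge) to give the endo 15β-OH, the C11 ketone is attacked from the β (endo) face because the α face is capped by axial C10 and its C1/C5 arms to give the equatorial 11α-OH, and the lactones are inert.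

## Compound list

| No. | Name | SMILES | Role |
|---|---|---|---|
| 1 | (S)-(+)-carvone | `CC1=CC[C@@H](CC1=O)C(C)=C` | starting material |
| 2 | 6-methylcarvone (C6 epimers) | `CC1=CC[C@@H](C(C)C1=O)C(C)=C` | intermediate |
| 3 | 6-(hydroxymethyl)-6-methylcarvone | `CC1=CC[C@@H]([C@@](C)(CO)C1=O)C(C)=C` | intermediate |
| 4 | hydroxy vinyl triflate | `CC1=C(OS(=O)(=O)C(F)(F)F)[C@](C)(CO)[C@H](CC1)C(C)=C` | intermediate |
| 5 | isopropenyl unsaturated lactone | `CC1=C2C(=O)OC[C@]2(C)[C@H](CC1)C(C)=C` | intermediate |
| 6 | conjugated A-ring lactone | `CC1=C2C(=O)OC[C@]2(C)CCC1` | intermediate |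
| 7 | cis-fused exo-methylene lactone | `C=C1CCC[C@@]2(C)COC(=O)[C@H]21` | intermediate |
| 8 | 3-methoxybenzoic acid | `COc1cccc(c1)C(=O)O` | starting material |
| 9 | 3-oxocyclohex-1-ene-1-carboxylic acid | `O=C1C=C(C(=O)O)CCC1` | intermediate |
| 10 | keto bis-lactone (C8 epimers) | `C1CC(=O)[C@H]2[C@@]3(CCC[C@@]4(C)COC(=O)[C@H]43)COC(=O)C2C1` | intermediate |
| 11 | acrolein | `C=CC=O` | starting material |
| 12 | C8 aldol adduct (C15 epimers) | `C1CC(=O)[C@H]2[C@@]3(CCC[C@@]4(C)COC(=O)[C@H]43)COC(=O)[C@]2(C1)C(O)C=C` | intermediate |
| 13 | vinyl ketone / enone | `C1=CC(=O)[C@H]2[C@@]3(CCC[C@@]4(C)COC(=O)[C@H]43)COC(=O)[C@]2(C1)C(=O)C=C` | intermediate |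
| 14 | 11,15-diketone | `C=C1[C@@H]2CC(=O)[C@H]3[C@@]4(CCC[C@@]5(C)COC(=O)[C@H]54)COC(=O)[C@]3(C2)C1=O` | intermediate |
| 15 | guidongnin | `C=C1[C@@H]2C[C@@H](O)[C@H]3[C@@]4(CCC[C@@]5(C)COC(=O)[C@H]54)COC(=O)[C@]3(C2)[C@@H]1O` | target |

## Step count

- Total steps: 12.
- Longest linear sequence: 11 (Steps 1–6 and 8–12).

## Steps most likely to fail

1. **Step 8 (proposed new step).**
   - Risks: the acyloxy radical may abstract H or decarboxylate, the C10 radical may be quenched early by thiol, or closure may go 5-exo.
   - Fallback (known chemistry): generate the same C10 radical reductively.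
     - Epoxidise 7 with mCPBA.
     - Open the epoxide with Cp2TiCl (Cp2TiCl2/Zn, collidine·HCl).
     - Trap the radical intermolecularly, Giese-type, with the 2,2,2-trifluoroethyl ester of 9. The C20 titanium alkoxide lactonises in situ.
     - Equilibrate C9 with DBU.
   - Cost: two extra steps.

2. **Step 9 (dianion aldol).**
   - Risks: reaction at C12, retro-aldol, or 1,4-addition.
   - Fallback: replace the reversible aldol with an irreversible alkylation and a radical D-ring closure.
     - TBSOTf/Et3N gives the C11 silyl enol ether.
     - KHMDS and 2,3-dibromopropene alkylate C8.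
     - Saegusa oxidation gives the enone.
     - (TMS)3SiH/AIBN drives a 5-exo vinyl-radical cyclisation.
     - SeO2/t-BuOOH followed by DMP gives 14.

3. **Step 11 (Rauhut–Currier closure to a bridged ring).**
   - Risks: vinyl ketone oligomerisation, or no closure next to the quaternary C8.
   - Fallback: use 2-bromoacrolein in Step 9. After IBX oxidation, close the α-bromo vinyl ketone onto C13 by vinyl-radical conjugate cyclisation (Bu3SnH/Et3B) or a reductive Heck reaction. Either gives 14 directly.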